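Charge for the product of two factors, not for conversion by itself. I had to choose the flask for the most mono adduct at the asked time.

all flasks: substrate 46 mM

|  | reagent | remark | time |
|---|---|---|---|
| maple | 0.89 equiv | run made earlier |  |
| elm | 1.8 equiv | run made earlier |  |
| birch | 4.3 equiv | run made earlier |  |
| west | 0.800 equiv |  | 80 min |
| east | 1.00 equiv |  | 80 min |
| south-east | 4.00 equiv |  | 80 min |

- maple (time / min: mono adduct / %, substrate / %): 4.00: 6.5, 93.5; 10.0: 13.9, 85.1; 20.0: 20.9, 74.0; 30.0: 25.2, 65.7; 40.0: 28.5, 59.2
- elm (time / min: mono adduct / %, substrate / %): 8.00: 21.5, 75.9; 15.0: 32.6, 61.9; 25.0: 40.4, 47.2; 30.0: 42.3, 41.6; 40.0: 44.6, 32.7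
- birch (time / min: mono adduct / %, substrate / %): 8.00: 42.2, 51.8; 15.0: 56.1, 31.4; 25.0: 60.4, 14.9; 30.0: 59.8, 10.0; 40.0: 56.4, 5.9

(readings scatter by 0.3 percentage points)

- candidate steps: substrate + reagent -> mono adduct; reagent + mono adduct <-> double product; mono adduct <-> isomer of the product

* final mono adduct, as a percentage of the substrate charged, for each flask in turn (west, east, south-east)

The first factor was conversion. Birch began as a pseudo-first-order decay, so I read a constant per minute per equivalent at a [substrate] of 46 mM, using its mean reagent over the first interval:

k' = 0.0203 /min

Conversions at 80 min followed from the second-order law; for south-east I assumed a steady 3.00 equivalents of reagent, its charge less one equivalent for the substrate: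

west: 52.5 %
east: 61.8 %
south-east: 99.2 %

The second factor was the late end. Birch at 40.0 min held a mono share of 59.9 %, the mono adduct as a fraction of the substrate consumed. Keeping that share unchanged, I reckoned:

west: 31.5 %
east: 37.1 %

But the birch share had been 66.4 % at 30.0 min, so it was still falling. South-east therefore needed a break-even share, the one at which it equals my east figure:

37.4 %

I chose south-east, and I gave it no point value beyond that test.

The forecast gave 28.5 %, 32.5 % and 38 %. Its east value stood lower than mine. Its south-east value stood higher than its east value. It held that “With 4 equiv, substrate is gone and mono adduct falls from about 55 to about 37–38%”.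

The flasks gave 30.4 %, 35.5 % and 46.0 %.

    substrate + reagent → mono adduct (k = 0.440 /M/min)
    reagent + mono adduct ⇌ double product (K = 9.40 /M, k = 0.0250 /M/min)
    mono adduct ⇌ isomer of the product (K = 0.960, k = 0.0220 /min)

South-east held a mono share of 46.3 %, lower than the birch reading but higher than the break-even. In west at 80.0 min, the forward rate of the isomer step used mono adduct 71 times faster than the forward rate of the double step. Taking each step net, west still made mono adduct 1.34 times faster than it used it.

The data are simulated from invented constants, and the scatter is random.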